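all flasks: coupling partner 0.465 M; free catalyst 1.5 mM

| flask | left-handed substrate | right-handed substrate | impurity | remark | time |
|---|---|---|---|---|---|
| dawn | 0.31 M | 0.31 M | 2.9 mM | run made earlier |  |
| dusk | 0.31 M | 0.31 M | 4.6 mM | run made earlier |  |
| winter | 0.62 M | 0.62 M | 2.1 mM | run made earlier |  |
| flask | 0.31 M | 0.31 M | 2.1 mM |  | 20 min |

| run | time / min | right-handed substrate / % | left-handed substrate / % | left-handed product / % |
|---|---|---|---|---|
| dawn | 1.00 | 49.3 | 47.5 | 2.4 |
| dawn | 3.00 | 48.3 | 46.9 | 3.6 |
| dawn | 6.00 | 48.8 | 45.9 | 3.6 |
| dawn | 8.00 | 48.3 | 46.6 | 3.4 |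
| dawn | 12.0 | 48.7 | 46.2 | 3.4 |
| dawn | 15.0 | 48.4 | 46.2 | 4.0 |
| dusk | 1.33 | 49.5 | 48.6 | 1.6 |
| dusk | 2.00 | 49.2 | 47.7 | 1.4 |
| dusk | 4.00 | 49.1 | 48.1 | 1.9 |
| dusk | 6.00 | 48.9 | 48.2 | 1.6 |
| dusk | 10.0 | 49.3 | 47.8 | 2.1 |
| dusk | 15.0 | 49.5 | 47.7 | 2.4 |
| winter | 3.00 | 48.3 | 46.5 | 3.4 |
| winter | 6.00 | 47.7 | 46.1 | 4.4 |
| winter | 10.0 | 48.1 | 45.6 | 4.4 |
| winter | 12.0 | 48.2 | 45.3 | 5.1 |
| winter | 15.0 | 47.7 | 45.1 | 4.7 |

(each reading ± 0.3 percentage points)

- free catalyst is single-handed; left-handed substrate and right-handed substrate are mirror images of each other, charged as a racemate, each of them at the stated concentration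
- the numbers in the tables scatter by 0.3 percentage points (one standard deviation)

- whether the excess of right-handed substrate over left-handed substrate among what is left of the two reaches 90% by 20 min (yes / no)
- the highest excess of right-handed substrate over left-handed substrate among what is left of the two up to 20 min

1. The flask held 2.1 mM of impurity against 1.5 mM of free catalyst, and I divided the two to get 1.40; this poison ratio, impurity charged per catalyst charged, meant that if each impurity killed one catalyst, a value above one ended the catalysis with impurity to spare.

2. The dawn run, at ratio 1.93, read an excess of 2.33% at its last reading, and the dusk run, at 3.07, read a lower 1.85%.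

3. With impurity charged above catalyst and the substrate held fixed, one-for-one killing makes the catalyst's working time go as ln([impurity]/([impurity]−[free catalyst])), with both taken as charged, which from the dawn run to this flask grew by a factor of 1.72, so, taking the excess to grow in step with that time, I reckoned a stalled excess near 4.00% for this flask, far below 90%.

4. The ratio left the height open: the winter run, with the flask's ratio at twice the substrate, read 2.80% at its last reading, lower than my figure for the flask.

5. The forecast said no with a top of 3.5%, lower than my figure, on the ground that “the catalyst is dying, not the substrate running out”.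

6. The flask gave no and a top of 3.47%.

    free catalyst + left-handed substrate ⇌ catalyst intermediate A (K = 6.90 /M, k = 3700 /M/min)
    free catalyst + right-handed substrate ⇌ catalyst intermediate B (K = 8.10 /M, k = 990 /M/min)
    coupling partner + catalyst intermediate A → free catalyst + left-handed product (k = 94.0 /M/min)
    coupling partner + catalyst intermediate B → free catalyst + right-handed product (k = 35.0 /M/min)
    free catalyst + impurity → spent catalyst (k = 2500 /M/min)
    coupling partner → decomposed reagent (k = 0.0460 /min)

One-for-one killing, reckoned from the ratio, gave 28.6% of the flask's impurity as remaining, and 29% stood at 20.0 min. The neighbouring flask, the same recipe charged with 5.3 × 10⁻⁴ M of impurity, had a ratio of 0.353, below one, so I reckoned 35.3% of its catalyst spent; at 20.0 min spent catalyst stood at 35.3% and impurity at 0%, and the top excess in that flask was 16.5%.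

The earlier runs and the new flask are calculated from invented constants; noise was put on by code.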